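**Retrosynthetic overview**
Halimane numbering: ring A = C1–C5 and C10 (C1=C10 olefin; C4 quaternary with methyl C19 and ester carbon C18); ring B = C5–C10 (C8 with methyl C17; C9 quaternary with methyl C20 and chain C11–C16, ester oxygen on C15).
Feature used: C8 and C9 are neighbours in ring B and C9 sits next to the C1=C10 olefin, so C9 with methyl C20 can be a tertiary allylic radical made from a C20=C9–C10=C1 diene, and C8–C17 can be the β- and α-carbons of a vinyl sulfone; the C8–C9 bond is cut.
Late stage: (Z)-cinnamate from a phenylpropiolate by semihydrogenation, C12–C13 by Negishi coupling of a C12 iodide with an (E)-vinyl iodide, C17 methyl by desulfonylation.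
Precursor: C9–C10 by Suzuki coupling of a ring A C10 enol triflate with a 2-alkenylboronate, vinyl sulfone by cross-metathesis, C10 oxygen placed by iodolactonisation of the Diels–Alder acid.
Ring order: ring A first (enantioselective Diels–Alder of methacrolein with (E)-octa-1,3,7-triene sets C4 and C5), ring B second (radical 6-exo closure sets C8 and C9).

Key step: step 12

Assumption on step 1: the (S)-configured oxazaborolidinium is taken to expose the face of the bound enal that leads to the (1S,2R)-adduct; if induction runs the other way, the (R)-catalyst is used and nothing else changes.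
Remark: (E)-octa-1,3,7-triene, 3-bromobut-3-en-1-ol, but-2-yn-1-ol and 3-phenylprop-2-ynoic acid are taken as commercial.

**Route**

Step 1
Reactants: 1 methacrolein; 2 (E)-octa-1,3,7-triene
Product: 3 (1S,2R)-2-(but-3-en-1-yl)-1-methylcyclohex-3-ene-1-carbaldehyde
Conditions: (S)-3,3-diphenyl-1-(o-tolyl)tetrahydro-1H,3H-pyrrolo[1,2-c][1,3,2]oxazaborole (20 mol %), (CF3SO2)2NH (16 mol %), CH2Cl2, −78 → −40 °C
Reagents that add atoms: none
Why: Catalytic enantioselective Diels–Alder reaction in which the substituted diene terminus bonds to the α-carbon of the Lewis-acid-bound enal (ortho rule), the formyl group sits endo and so ends cis to the butenyl chain, and the chiral oxazaborolidinium shields one enal face, so C4 and C5 are set together while the isolated terminal alkene stays out.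

Step 2
Reactants: 3 (1S,2R)-2-(but-3-en-1-yl)-1-methylcyclohex-3-ene-1-carbaldehyde
Product: 4 (1S,2R)-2-(but-3-en-1-yl)-1-methylcyclohex-3-ene-1-carboxylic acid
Conditions: NaClO2, NaH2PO4, 2-methylbut-2-ene, t-BuOH/H2O, 0 °C → rt
Reagents that add atoms: sodium chlorite, [Na+].[O-]Cl=O
Why: Pinnick oxidation converts the hindered aldehyde to the acid without touching either alkene because the hypochlorite by-product is scavenged.

Step 3
Reactants: 4 (1S,2R)-2-(but-3-en-1-yl)-1-methylcyclohex-3-ene-1-carboxylic acid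
Product: 5 (1S,4S,5S,8S)-8-(but-3-en-1-yl)-4-iodo-1-methyl-6-oxabicyclo[3.2.1]octan-7-one
Conditions: I2, NaHCO3, MeCN/H2O, 0 °C, dark
Reagents that add atoms: iodine, II
Why: Iodolactonisation of a cyclohex-3-enecarboxylate gives the bridged γ-lactone by anti addition, the carboxylate reaching only C10 on its own face and iodine entering C1 on the other, which fixes oxygen at C10 regiospecifically, while the butenyl alkene has no lactone of workable size open to it.

Step 4
Reactants: 5 (1S,4S,5S,8S)-8-(but-3-en-1-yl)-4-iodo-1-methyl-6-oxabicyclo[3.2.1]octan-7-one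
Product: 6 (1S,5R,8S)-8-(but-3-en-1-yl)-1-methyl-6-oxabicyclo[3.2.1]octan-7-one
Conditions: Bu3SnH, AIBN (cat.), toluene, 80 °C
Reagents that add atoms: none
Why: Radical dehalogenation with tin hydride removes the secondary iodide, and the C1 radical cannot cyclise because the butenyl chain is held equatorial on the one-carbon bridge of the rigid bicycle.

Step 5
Reactants: 6 (1S,5R,8S)-8-(but-3-en-1-yl)-1-methyl-6-oxabicyclo[3.2.1]octan-7-one
Product: 8 methyl (1S,2S,3R)-2-(but-3-en-1-yl)-3-hydroxy-1-methylcyclohexane-1-carboxylate, via potassium hydroxy carboxylate 7 (not isolated)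
Conditions: KOH (1.05 equiv), MeOH/H2O, 60 °C; evaporate; MeI, DMF, rt
Reagents that add atoms: potassium hydroxide, [K+].[OH-]; iodomethane, CI
Why: Saponification opens the strained lactone irreversibly as the carboxylate, and O-alkylation of that carboxylate with iodomethane then gives the methyl ester without a reversible transesterification that could fall back to the lactone.

Step 6
Reactants: 8 methyl (1S,2S,3R)-2-(but-3-en-1-yl)-3-hydroxy-1-methylcyclohexane-1-carboxylate
Product: 9 methyl (1S,2S)-2-(but-3-en-1-yl)-1-methyl-3-oxocyclohexane-1-carboxylate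
Conditions: Dess–Martin periodinane, CH2Cl2, 0 °C → rt
Reagents that add atoms: none
Why: Dess–Martin oxidation of the secondary alcohol gives the C10 ketone under non-basic conditions, so the enolisable C5 centre is not epimerised and relactonisation is ruled out.

Step 7
Reactants: 9 methyl (1S,2S)-2-(but-3-en-1-yl)-1-methyl-3-oxocyclohexane-1-carboxylate
Product: 11 methyl (1S,2S)-2-(but-3-en-1-yl)-1-methyl-3-{[(trifluoromethyl)sulfonyl]oxy}cyclohex-3-ene-1-carboxylate, via lithium enolate 10 (not isolated)
Conditions: LiN(i-Pr)2, THF, −78 °C; then PhN(SO2CF3)2, −78 → 0 °C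
Reagents that add atoms: N-phenylbis(trifluoromethanesulfonimide), O=S(=O)(N(c1ccccc1)S(=O)(=O)C(F)(F)F)C(F)(F)F
Why: Kinetic enolate formation and O-triflation, in which the amide base removes a C1 methylene proton and not the hindered tertiary C5–H next to the quaternary C4, so the C1=C10 enol triflate forms and C5 is untouched.

Step 8
Reactants: 11 methyl (1S,2S)-2-(but-3-en-1-yl)-1-methyl-3-{[(trifluoromethyl)sulfonyl]oxy}cyclohex-3-ene-1-carboxylate; 12 phenyl vinyl sulfone
Product: 13 methyl (1S,2S)-1-methyl-2-[(E)-4-(phenylsulfonyl)but-3-en-1-yl]-3-{[(trifluoromethyl)sulfonyl]oxy}cyclohex-3-ene-1-carboxylate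
Conditions: 12 (3 equiv), (H2IMes)Cl2Ru=CH(C6H4-2-O-i-Pr) (second-generation Hoveyda–Grubbs catalyst, 5 mol %), CH2Cl2, 40 °C
Reagents that add atoms: none
Why: Olefin cross-metathesis of the terminal alkene with the electron-poor vinyl sulfone gives the (E)-vinyl sulfone, the trisubstituted enol triflate olefin being inert, and it is placed after all enolate and radical steps and before the diene exists so that no ring-closing metathesis can compete.

Step 9
Reactants: 14 3-bromobut-3-en-1-ol
Product: 15 (3-bromobut-3-en-1-yloxy)(tert-butyl)dimethylsilane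
Conditions: t-BuMe2SiCl, imidazole, CH2Cl2, rt
Reagents that add atoms: tert-butyldimethylsilyl chloride, CC(C)(C)[Si](C)(C)Cl
Why: Standard silylation protects the primary alcohol for the organolithium step.

Step 10
Reactants: 15 (3-bromobut-3-en-1-yloxy)(tert-butyl)dimethylsilane
Product: 17 2-[4-(tert-butyldimethylsilyloxy)but-1-en-2-yl]-4,4,5,5-tetramethyl-1,3,2-dioxaborolane, via alkenyllithium 16 (not isolated)
Conditions: t-BuLi (2.1 equiv), Et2O, −78 °C; then i-PrOBpin, −78 °C → rt
Reagents that add atoms: 2-isopropoxy-4,4,5,5-tetramethyl-1,3,2-dioxaborolane, CC(C)OB1OC(C)(C)C(C)(C)O1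
Why: Bromine–lithium exchange and borylation of the alkenyllithium give the 1,1-disubstituted alkenylboronate with the boron fixed on the internal carbon.

Step 11
Reactants: 13 methyl (1S,2S)-1-methyl-2-[(E)-4-(phenylsulfonyl)but-3-en-1-yl]-3-{[(trifluoromethyl)sulfonyl]oxy}cyclohex-3-ene-1-carboxylate; 17 2-[4-(tert-butyldimethylsilyloxy)but-1-en-2-yl]-4,4,5,5-tetramethyl-1,3,2-dioxaborolane
Product: 18 methyl (1S,2R)-3-[4-(tert-butyldimethylsilyloxy)but-1-en-2-yl]-1-methyl-2-[(E)-4-(phenylsulfonyl)but-3-en-1-yl]cyclohex-3-ene-1-carboxylate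
Conditions: Pd(OAc)2 (5 mol %), SPhos (10 mol %), K3PO4, THF/H2O, rt
Reagents that add atoms: none
Why: Suzuki–Miyaura coupling of the enol triflate with the alkenylboronate forms the C9–C10 bond and the diene, and a catalyst that transmetalates at room temperature is chosen so that coupling outruns insertion of the tethered vinyl sulfone.

Step 12
Reactants: 18 methyl (1S,2R)-3-[4-(tert-butyldimethylsilyloxy)but-1-en-2-yl]-1-methyl-2-[(E)-4-(phenylsulfonyl)but-3-en-1-yl]cyclohex-3-ene-1-carboxylate
Product: 19 methyl (4S,5R,8R,9S)-12-[(tert-butyldimethylsilyl)oxy]-17-(phenylsulfonyl)-13,14,15,16-tetranorhalim-1(10)-en-18-oate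
Conditions: Fe(acac)3 (30 mol %), PhSiH3 (2.0 equiv), EtOH/HOCH2CH2OH (5:1), degassed, 60 °C
Reagents that add atoms: none
Why: Proposed new method: the iron hydride that Fe(acac)3 and PhSiH3 form in ethanol should give a hydrogen atom to the unhindered, electron-rich terminal carbon C20 of the diene, the tertiary allylic radical so formed (spin on C9 and C1) adds through C9 to C8 of the (E)-vinyl sulfone, and the α-sulfonyl radical on C17 is then reduced and protonated. The closest known reaction is the Fe(acac)3/PhSiH3 reductive coupling of unconjugated 1,1-disubstituted olefins with vinyl sulfones (hydrogen-atom-transfer Giese cyclisation), and what is new is that a conjugated diene accepts the hydrogen atom and a stabilised allylic radical does the addition. Ring B closes in the 6-exo-trig mode, the only sensible one, since closure through C1 would give a bridged medium ring. C9 is controlled by the allyl radical geometry inherited from the s-trans diene: C20 lies syn to C5, the tether leaves C5 pseudo-equatorially (H5 pseudo-axial on ring A) and reaches the face of C9 opposite H5 through a chair, so C20 turns axial on ring B on the side of H5 and C11 stays in the plane of the C1–C10 olefin. C8 is controlled by the same chair, in which the sulfonyl-bearing C17 takes the equatorial place and thus ends cis to C20. The step needs initiation at the diene and not at the electron-poor vinyl sulfone, which the polarity of iron-hydride hydrogen-atom transfer secures, delivery of hydrogen to C20 and not C1, which the free methylene secures, and survival of the trisubstituted C1–C10 olefin of the product, for which the silane is kept to a small excess.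

Step 13
Reactants: 19 methyl (4S,5R,8R,9S)-12-[(tert-butyldimethylsilyl)oxy]-17-(phenylsulfonyl)-13,14,15,16-tetranorhalim-1(10)-en-18-oate
Product: 20 methyl (4S,5R,8R,9S)-12-[(tert-butyldimethylsilyl)oxy]-13,14,15,16-tetranorhalim-1(10)-en-18-oate
Conditions: Mg turnings, MeOH, 50 °C
Reagents that add atoms: none
Why: Reductive desulfonylation by electron transfer from magnesium in methanol cleaves the alkyl–sulfonyl bond and leaves the C17 methyl, the isolated olefin, the methyl ester and the silyl ether being inert and C8 (β to sulfur) not epimerisable.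

Step 14
Reactants: 20 methyl (4S,5R,8R,9S)-12-[(tert-butyldimethylsilyl)oxy]-13,14,15,16-tetranorhalim-1(10)-en-18-oate
Product: 21 methyl (4S,5R,8R,9S)-12-hydroxy-13,14,15,16-tetranorhalim-1(10)-en-18-oate
Conditions: Bu4NF, THF, rt
Reagents that add atoms: none
Why: Fluoride desilylation frees the primary C12 alcohol, which is too far from the hindered C18 ester to lactonise.

Step 15
Reactants: 21 methyl (4S,5R,8R,9S)-12-hydroxy-13,14,15,16-tetranorhalim-1(10)-en-18-oate
Product: 22 methyl (4S,5R,8R,9S)-12-iodo-13,14,15,16-tetranorhalim-1(10)-en-18-oate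
Conditions: I2, PPh3, imidazole, CH2Cl2, 0 °C → rt
Reagents that add atoms: iodine, II
Why: Appel-type iodination converts the unhindered primary alcohol to the iodide by SN2 displacement of the oxyphosphonium.

Step 16
Reactants: 23 but-2-yn-1-ol
Product: 24 (but-2-yn-1-yloxy)(tert-butyl)dimethylsilane
Conditions: t-BuMe2SiCl, imidazole, CH2Cl2, rt
Reagents that add atoms: tert-butyldimethylsilyl chloride, CC(C)(C)[Si](C)(C)Cl
Why: Standard silylation masks the hydroxyl before hydrozirconation.

Step 17
Reactants: 24 (but-2-yn-1-yloxy)(tert-butyl)dimethylsilane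
Product: 26 tert-butyl{[(2E)-3-iodobut-2-en-1-yl]oxy}dimethylsilane, via alkenylzirconocene chloride 25 (not isolated)
Conditions: Cp2Zr(H)Cl (1.5 equiv), THF, 50 °C; then I2, 0 °C
Reagents that add atoms: iodine, II
Why: Hydrozirconation adds H and Zr syn across the alkyne, equilibration with excess hydride places zirconium on the less hindered methyl-bearing carbon, and iodinolysis with retention gives the (E)-vinyl iodide.

Step 18
Reactants: 22 methyl (4S,5R,8R,9S)-12-iodo-13,14,15,16-tetranorhalim-1(10)-en-18-oate; 26 tert-butyl{[(2E)-3-iodobut-2-en-1-yl]oxy}dimethylsilane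
Product: 28 methyl (4S,5R,8R,9S,13E)-15-[(tert-butyldimethylsilyl)oxy]halima-1(10),13-dien-18-oate, via alkylzinc iodide 27 (not isolated)
Conditions: Zn dust, LiCl, THF, 40 °C; then 26, Pd(OAc)2 (3 mol %), SPhos (6 mol %), THF, rt → 40 °C
Reagents that add atoms: none
Why: Direct zinc insertion into the primary iodide tolerates the ester, and Negishi coupling of the alkylzinc with the vinyl iodide forms C12–C13 with retention of the (E) geometry.

Step 19
Reactants: 28 methyl (4S,5R,8R,9S,13E)-15-[(tert-butyldimethylsilyl)oxy]halima-1(10),13-dien-18-oate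
Product: 29 methyl (4S,5R,8R,9S,13E)-15-hydroxyhalima-1(10),13-dien-18-oate
Conditions: Bu4NF, THF, 0 °C → rt
Reagents that add atoms: none
Why: Fluoride desilylation releases the allylic C15 alcohol without touching the hindered methyl ester.

Step 20
Reactants: 29 methyl (4S,5R,8R,9S,13E)-15-hydroxyhalima-1(10),13-dien-18-oate; 30 3-phenylprop-2-ynoic acid
Product: 31 methyl (4S,5R,8R,9S,13E)-15-[(3-phenylprop-2-ynoyl)oxy]halima-1(10),13-dien-18-oate
Conditions: DCC, DMAP (10 mol %), CH2Cl2, 0 °C
Reagents that add atoms: none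
Why: Steglich esterification acylates the primary allylic alcohol at low temperature without allylic transposition.

Step 21
Reactants: 31 methyl (4S,5R,8R,9S,13E)-15-[(3-phenylprop-2-ynoyl)oxy]halima-1(10),13-dien-18-oate
Product: 32 methyl (4S,5R,8R,9S,13E)-15-{[(2Z)-3-phenylprop-2-enoyl]oxy}halima-1(10),13-dien-18-oate (CNP0296075.1)
Conditions: H2 (1 atm), Pd/CaCO3 poisoned with Pb(OAc)2 (Lindlar catalyst), quinoline, EtOAc, rt, stopped after one equivalent of H2
Reagents that add atoms: none
Why: Lindlar semihydrogenation adds H2 syn to the alkyne and gives the (Z)-cinnamate, the two trisubstituted olefins being too hindered to react on the poisoned catalyst.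

**Compound list**
1 | methacrolein (2-methylprop-2-enal) | CC(=C)C=O | starting material
2 | (E)-octa-1,3,7-triene | C=C/C=C/CCC=C | starting material
3 | (1S,2R)-2-(but-3-en-1-yl)-1-methylcyclohex-3-ene-1-carbaldehyde | O=C[C@@]1(C)CCC=C[C@H]1CCC=C | intermediate
4 | (1S,2R)-2-(but-3-en-1-yl)-1-methylcyclohex-3-ene-1-carboxylic acid | OC(=O)[C@@]1(C)CCC=C[C@H]1CCC=C | intermediate
5 | (1S,4S,5S,8S)-8-(but-3-en-1-yl)-4-iodo-1-methyl-6-oxabicyclo[3.2.1]octan-7-one (iodine anti to the lactone oxygen; butenyl syn to the lactone bridge) | O=C1O[C@@H]2[C@@H](I)CC[C@@]1(C)[C@@H]2CCC=C | intermediate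
6 | (1S,5R,8S)-8-(but-3-en-1-yl)-1-methyl-6-oxabicyclo[3.2.1]octan-7-one | O=C1O[C@@H]2CCC[C@@]1(C)[C@@H]2CCC=C | intermediate
7 | potassium (1S,2S,3R)-2-(but-3-en-1-yl)-3-hydroxy-1-methylcyclohexane-1-carboxylate | [K+].[O-]C(=O)[C@@]1(C)CCC[C@@H](O)[C@H]1CCC=C | intermediate
8 | methyl (1S,2S,3R)-2-(but-3-en-1-yl)-3-hydroxy-1-methylcyclohexane-1-carboxylate | COC(=O)[C@@]1(C)CCC[C@@H](O)[C@H]1CCC=C | intermediate
9 | methyl (1S,2S)-2-(but-3-en-1-yl)-1-methyl-3-oxocyclohexane-1-carboxylate | COC(=O)[C@@]1(C)CCCC(=O)[C@H]1CCC=C | intermediate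
10 | lithium enolate of 9 (C1=C10 enolate) | [Li+].COC(=O)[C@@]1(C)CCC=C([O-])[C@H]1CCC=C | intermediate
11 | methyl (1S,2S)-2-(but-3-en-1-yl)-1-methyl-3-{[(trifluoromethyl)sulfonyl]oxy}cyclohex-3-ene-1-carboxylate | COC(=O)[C@@]1(C)CCC=C(OS(=O)(=O)C(F)(F)F)[C@H]1CCC=C | intermediate
12 | phenyl vinyl sulfone | C=CS(=O)(=O)c1ccccc1 | starting material
13 | methyl (1S,2S)-1-methyl-2-[(E)-4-(phenylsulfonyl)but-3-en-1-yl]-3-{[(trifluoromethyl)sulfonyl]oxy}cyclohex-3-ene-1-carboxylate | COC(=O)[C@@]1(C)CCC=C(OS(=O)(=O)C(F)(F)F)[C@H]1CC/C=C/S(=O)(=O)c1ccccc1 | intermediate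
14 | 3-bromobut-3-en-1-ol | OCCC(Br)=C | starting material
15 | (3-bromobut-3-en-1-yloxy)(tert-butyl)dimethylsilane | C=C(Br)CCO[Si](C)(C)C(C)(C)C | intermediate
16 | [4-(tert-butyldimethylsilyloxy)but-1-en-2-yl]lithium | [Li]C(=C)CCO[Si](C)(C)C(C)(C)C | intermediate
17 | 2-[4-(tert-butyldimethylsilyloxy)but-1-en-2-yl]-4,4,5,5-tetramethyl-1,3,2-dioxaborolane | C=C(CCO[Si](C)(C)C(C)(C)C)B1OC(C)(C)C(C)(C)O1 | intermediate
18 | methyl (1S,2R)-3-[4-(tert-butyldimethylsilyloxy)but-1-en-2-yl]-1-methyl-2-[(E)-4-(phenylsulfonyl)but-3-en-1-yl]cyclohex-3-ene-1-carboxylate | COC(=O)[C@@]1(C)CCC=C(C(=C)CCO[Si](C)(C)C(C)(C)C)[C@H]1CC/C=C/S(=O)(=O)c1ccccc1 | intermediate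
19 | methyl (4S,5R,8R,9S)-12-[(tert-butyldimethylsilyl)oxy]-17-(phenylsulfonyl)-13,14,15,16-tetranorhalim-1(10)-en-18-oate | COC(=O)[C@@]1(C)CCC=C2[C@H]1CC[C@@H](CS(=O)(=O)c3ccccc3)[C@]2(C)CCO[Si](C)(C)C(C)(C)C | intermediate
20 | methyl (4S,5R,8R,9S)-12-[(tert-butyldimethylsilyl)oxy]-13,14,15,16-tetranorhalim-1(10)-en-18-oate | COC(=O)[C@@]1(C)CCC=C2[C@H]1CC[C@@H](C)[C@]2(C)CCO[Si](C)(C)C(C)(C)C | intermediate
21 | methyl (4S,5R,8R,9S)-12-hydroxy-13,14,15,16-tetranorhalim-1(10)-en-18-oate | COC(=O)[C@@]1(C)CCC=C2[C@H]1CC[C@@H](C)[C@]2(C)CCO | intermediate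
22 | methyl (4S,5R,8R,9S)-12-iodo-13,14,15,16-tetranorhalim-1(10)-en-18-oate | COC(=O)[C@@]1(C)CCC=C2[C@H]1CC[C@@H](C)[C@]2(C)CCI | intermediate
23 | but-2-yn-1-ol | CC#CCO | starting material
24 | (but-2-yn-1-yloxy)(tert-butyl)dimethylsilane | CC#CCO[Si](C)(C)C(C)(C)C | intermediate
25 | chlorobis(cyclopentadienyl)[(2E)-4-(tert-butyldimethylsilyloxy)but-2-en-2-yl]zirconium | C/C(=C\CO[Si](C)(C)C(C)(C)C)[Zr](Cl)(C1C=CC=C1)C1C=CC=C1 | intermediate
26 | tert-butyl{[(2E)-3-iodobut-2-en-1-yl]oxy}dimethylsilane | I/C(C)=C/CO[Si](C)(C)C(C)(C)C | intermediate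
27 | [(4S,5R,8R,9S)-18-methoxy-18-oxo-13,14,15,16-tetranorhalim-1(10)-en-12-yl]zinc iodide | COC(=O)[C@@]1(C)CCC=C2[C@H]1CC[C@@H](C)[C@]2(C)CC[Zn]I | intermediate
28 | methyl (4S,5R,8R,9S,13E)-15-[(tert-butyldimethylsilyl)oxy]halima-1(10),13-dien-18-oate | COC(=O)[C@@]1(C)CCC=C2[C@H]1CC[C@@H](C)[C@]2(C)CC/C(C)=C/CO[Si](C)(C)C(C)(C)C | intermediate
29 | methyl (4S,5R,8R,9S,13E)-15-hydroxyhalima-1(10),13-dien-18-oate | COC(=O)[C@@]1(C)CCC=C2[C@H]1CC[C@@H](C)[C@]2(C)CC/C(C)=C/CO | intermediate
30 | 3-phenylprop-2-ynoic acid | OC(=O)C#Cc1ccccc1 | starting material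
31 | methyl (4S,5R,8R,9S,13E)-15-[(3-phenylprop-2-ynoyl)oxy]halima-1(10),13-dien-18-oate | COC(=O)[C@@]1(C)CCC=C2[C@H]1CC[C@@H](C)[C@]2(C)CC/C(C)=C/COC(=O)C#Cc1ccccc1 | intermediate
32 | methyl (4S,5R,8R,9S,13E)-15-{[(2Z)-3-phenylprop-2-enoyl]oxy}halima-1(10),13-dien-18-oate (CNP0296075.1) | COC(=O)[C@@]1(C)CCC=C2[C@H]1CC[C@@H](C)[C@]2(C)CC/C(C)=C/COC(=O)/C=C\c1ccccc1 | target

**Step count**
Total: 21 steps. Longest linear sequence: 17 steps (steps 1–8, 11–15, 18–21).

**Steps most likely to fail**

Step 12. The stabilised allylic radical may take a second hydrogen atom (net reduction of the diene) or give the first one back before the slow 6-exo addition occurs. Rotation about C9–C10 or an axial placing of C17 in the chair would erode the configuration at C9 or C8, and prolonged exposure could reduce the C1–C10 olefin of the product. The fallback reaches the same allylic radical by established chemistry and sets out from 18. One equivalent of anhydrous HCl (ether solution, CH2Cl2, −78 °C) should add across the diene in the Markovnikov sense to give the tertiary allylic chloride methyl (1S,2S)-3-[4-(tert-butyldimethylsilyloxy)-2-chlorobutan-2-yl]-1-methyl-2-[(E)-4-(phenylsulfonyl)but-3-en-1-yl]cyclohex-3-ene-1-carboxylate F1 (either epimer at the chlorine-bearing carbon, or its allylic isomer, leads to the same radical). Slow addition of Bu3SnH with AIBN in benzene at 80 °C, the known tin hydride cyclisation of an allyl radical from an allylic halide onto an activated alkene, should then close ring B and come back to the route at 19.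

Step 1. An α-methyl enal with an open-chain monoalkyl diene may show incomplete endo preference and insufficient facial discrimination, which would lower both the cis relationship at C4/C5 and the enantiomeric purity. The fallback separates the two tasks and sets out from 2. (R)-4-Benzyloxazolidin-2-one is N-acylated (n-BuLi, acryloyl chloride, THF, −78 °C) to (R)-3-acryloyl-4-benzyloxazolidin-2-one F2. Its Et2AlCl-promoted Diels–Alder reaction with 2 (CH2Cl2, −78 °C) proceeds through the chelated s-cis imide, which is attacked endo on the face away from the benzyl group, and should give (R)-4-benzyl-3-{[(1S,2R)-2-(but-3-en-1-yl)cyclohex-3-en-1-yl]carbonyl}oxazolidin-2-one F3 with C5 set. LiOH/H2O2 (THF/H2O, 0 °C) removes the auxiliary to give (1S,2R)-2-(but-3-en-1-yl)cyclohex-3-ene-1-carboxylic acid F4. Methylation of its dianion (LiN(i-Pr)2, 2.2 equiv, THF, 0 °C; MeI) should occur anti to the neighbouring butenyl group, which sets C4 and comes back to the route at 4.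

Step 11. After oxidative addition the alkenylpalladium triflate may insert the tethered vinyl sulfone (5-exo Heck closure onto C8) faster than it transmetalates, and aqueous base may add to the vinyl sulfone or shift it to the allyl sulfone. The fallback keeps the sulfone out of the palladium step and sets out from 11. Oxidative cleavage of the terminal alkene (OsO4 cat., NaIO4, 2,6-lutidine, dioxane/H2O), which the electron-poor enol triflate olefin should survive, gives methyl (1S,2S)-1-methyl-2-(3-oxopropyl)-3-{[(trifluoromethyl)sulfonyl]oxy}cyclohex-3-ene-1-carboxylate F5. Suzuki coupling with 17 under the conditions of step 11 gives methyl (1S,2R)-3-[4-(tert-butyldimethylsilyloxy)but-1-en-2-yl]-1-methyl-2-(3-oxopropyl)cyclohex-3-ene-1-carboxylate F6. Horner–Wadsworth–Emmons olefination with (EtO)2P(O)CH2SO2Ph (LiCl, DBU, MeCN, rt) then installs the (E)-vinyl sulfone and comes back to the route at 18.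

**Further compounds**
F1 | step 12 | methyl (1S,2S)-3-[4-(tert-butyldimethylsilyloxy)-2-chlorobutan-2-yl]-1-methyl-2-[(E)-4-(phenylsulfonyl)but-3-en-1-yl]cyclohex-3-ene-1-carboxylate (epimers at the C–Cl carbon) | COC(=O)[C@@]1(C)CCC=C(C(C)(Cl)CCO[Si](C)(C)C(C)(C)C)[C@H]1CC/C=C/S(=O)(=O)c1ccccc1
F2 | step 1 | (R)-3-acryloyl-4-benzyloxazolidin-2-one | C=CC(=O)N1[C@H](Cc2ccccc2)COC1=O
F3 | step 1 | (R)-4-benzyl-3-{[(1S,2R)-2-(but-3-en-1-yl)cyclohex-3-en-1-yl]carbonyl}oxazolidin-2-one | O=C([C@H]1CCC=C[C@H]1CCC=C)N1[C@H](Cc2ccccc2)COC1=O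
F4 | step 1 | (1S,2R)-2-(but-3-en-1-yl)cyclohex-3-ene-1-carboxylic acid | OC(=O)[C@H]1CCC=C[C@H]1CCC=C
F5 | step 11 | methyl (1S,2S)-1-methyl-2-(3-oxopropyl)-3-{[(trifluoromethyl)sulfonyl]oxy}cyclohex-3-ene-1-carboxylate | COC(=O)[C@@]1(C)CCC=C(OS(=O)(=O)C(F)(F)F)[C@H]1CCC=O
F6 | step 11 | methyl (1S,2R)-3-[4-(tert-butyldimethylsilyloxy)but-1-en-2-yl]-1-methyl-2-(3-oxopropyl)cyclohex-3-ene-1-carboxylate | COC(=O)[C@@]1(C)CCC=C(C(=C)CCO[Si](C)(C)C(C)(C)C)[C@H]1CCC=O
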